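**Retrosynthetic overview**
- The strategy rests on the only stereocentre, C3 of the 4-hydroxy-3-methylbutyl chain on C3' of ring B. It bears the methyl group and is bonded to the CH2OH carbon, so it maps onto C2 of an (E)-2-methyl-4-arylbut-2-enal whose C2=C3 bond an ene-reductase can reduce on one face.
- Late disconnections are the three O-benzyl groups, the C3–OH bond of ring C, the O1–C2 bond of ring C (oxidative chalcone cyclisation), and the chalcone Cα=Cβ bond (aldol union of a ring-A ketone with a ring-B aldehyde).
- In the ring-B aldehyde, CHO comes from ArBr (Li exchange, DMF) and the chain from an ortho-allyl group (Claisen rearrangement) extended by cross-metathesis with methacrolein. The ring-A ketone comes from para-hydroxylation of a phloracetophenone ether.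
- Rings A and B are bought as arenes. The pyranone ring C is the only ring formed, and it is closed after the stereocentre is in place.

Key step: step 5

Assumption: the side-chain centre written [C@H] in the target SMILES is (S) (CH2OH > CH2CH2Ar > CH3 > H). Every chiral compound below carries this configuration.

**Step 1**
Reactants: 1 4-bromophenol; 2 allyl bromide
Product: 3 1-(allyloxy)-4-bromobenzene
Conditions: K2CO3, acetone, reflux
Reagents that add atoms: none
Why: Williamson ether synthesis: the potassium phenoxide of 1 displaces bromide from the unhindered allylic halide 2 in an SN2 reaction, and O-alkylation prevails in a polar aprotic solvent.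

**Step 2**
Reactants: 3 1-(allyloxy)-4-bromobenzene
Product: 5 2-allyl-4-bromophenol, via 6-allyl-4-bromocyclohexa-2,4-dienone 4 (not isolated)
Conditions: PhNEt2, 200 °C, N2
Reagents that add atoms: none
Why: Aromatic Claisen rearrangement: the concerted [3,3]-sigmatropic shift moves the allyl group to one of the two equivalent ortho carbons (the para carbon is blocked by Br) to give dienone 4, which tautomerises to the phenol.

**Step 3**
Reactants: 5 2-allyl-4-bromophenol
Product: 6 2-allyl-1-(benzyloxy)-4-bromobenzene
Conditions: BnBr, K2CO3, DMF, 50 °C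
Reagents that add atoms: benzyl bromide, BrCc1ccccc1
Why: Williamson benzylation caps the phenol, which would otherwise coordinate to the Ru carbene and later add to the enal in an intramolecular oxa-Michael reaction, with a group that leaves in the final hydrogenolysis.

**Step 4**
Reactants: 6 2-allyl-1-(benzyloxy)-4-bromobenzene; 7 methacrolein
Product: 8 (E)-4-[2-(benzyloxy)-5-bromophenyl]-2-methylbut-2-enal
Conditions: Hoveyda–Grubbs II (3 mol %), 7 (8 equiv, freshly distilled), 1,4-benzoquinone (10 mol %), CH2Cl2, 40 °C; chromatography to the pure E isomer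
Reagents that add atoms: none
Why: Olefin cross-metathesis of a readily homodimerising terminal alkene with an electron-poor 1,1-disubstituted partner that does not homodimerise is selective for the cross product, the trisubstituted enal is expected mainly as the thermodynamically preferred E isomer, and benzoquinone scavenges Ru hydrides that would move the allyl double bond into conjugation with the arene.

**Step 5**
Reactants: 8 (E)-4-[2-(benzyloxy)-5-bromophenyl]-2-methylbut-2-enal
Product: 10 (S)-4-[2-(benzyloxy)-5-bromophenyl]-2-methylbutan-1-ol, via (S)-2-methylbutanal 9 (not isolated)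
Conditions: OYE-family ene-reductase ((S)-selective hit of a panel, e.g. yeast OYE2), NADP+ (cat.), D-glucose (3 equiv), glucose dehydrogenase, KPi buffer (100 mM, pH 7.0)/MTBE 4:1, 30 °C; once 8 is consumed: horse-liver ADH, NAD+ (cat.), same pot
Reagents that add atoms: none
Why: Ene-reductase/alcohol dehydrogenase cascade (asymmetric bioreduction of an activated alkene): the aldehyde oxygen of 8 is held by the two hydrogen-bond donors (His/Asn or His/His) above the flavin, reduced FMN transfers hydride from N5 to the β-carbon C3, and the conserved tyrosine protonates the α-carbon C2 from the opposite face, so that H2 is added anti and aldehyde 9 results; the ADH then passes hydride from NADH to C1, giving three new C–H bonds in all. The closest known reaction type is the Old Yellow Enzyme reduction of (E)-α-methylcinnamaldehydes and (E)-2-methylalk-2-enals coupled in one pot to ADH reduction, which furnishes 2-methyl primary alcohols. No ring is closed in this step. The new stereocentre at C2 is controlled by the enzyme, which presents only one face of C2 to the tyrosine once the single (E) isomer is bound in its normal orientation; yeast OYE1–3-type enzymes are expected to give the (S) aldehyde, and the choice is to be confirmed by a panel screen with chiral HPLC read-out. The step needs enantioface selectivity and C=C-before-C=O chemoselectivity: the first is secured by the geometrically pure enal with its small α-methyl and flexible β-CH2Ar group, the second by withholding the ADH until 8 is gone, because the allylic alcohol would be a dead end for the ene-reductase. Near-neutral pH, the MTBE phase and prompt ADH addition should keep 9 from racemising by enolisation, and ArBr and the benzyl ether are inert to both enzymes.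

**Step 6**
Reactants: 10 (S)-4-[2-(benzyloxy)-5-bromophenyl]-2-methylbutan-1-ol
Product: 11 1-(benzyloxy)-2-[(S)-4-(benzyloxy)-3-methylbutyl]-4-bromobenzene
Conditions: NaH, BnBr, Bu4NI (cat.), THF, 0 °C → rt
Reagents that add atoms: benzyl bromide, BrCc1ccccc1
Why: Williamson etherification of the primary alkoxide, in which the neighbouring stereocentre carries no acidic hydrogen and no leaving group and is therefore untouched, while ArBr is inert to NaH.

**Step 7**
Reactants: 11 1-(benzyloxy)-2-[(S)-4-(benzyloxy)-3-methylbutyl]-4-bromobenzene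
Product: 14 4-(benzyloxy)-3-[(S)-4-(benzyloxy)-3-methylbutyl]benzaldehyde, via aryllithium 12 (not isolated), via lithium hemiaminal alkoxide 13 (not isolated)
Conditions: n-BuLi, THF, −78 °C; DMF, −78 → 0 °C; H2O
Reagents that add atoms: N,N-dimethylformamide, CN(C)C=O
Why: Bromine–lithium exchange is much faster at −78 °C than deprotonation of the benzylic ether positions, aryllithium 12 adds to DMF (Bouveault-type formylation), and adduct 13 persists until the aqueous quench, so that a second addition cannot take place.

**Step 8**
Reactants: 15 2',4'-dihydroxy-6'-methoxyacetophenone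
Product: 16 4'-(benzyloxy)-2'-hydroxy-6'-methoxyacetophenone
Conditions: BnBr (1.0 equiv), K2CO3, acetone, reflux
Reagents that add atoms: benzyl bromide, BrCc1ccccc1
Why: Chemoselective Williamson benzylation: the 2'-OH is tied up in a hydrogen bond to the acetyl C=O and is much less nucleophilic, so one equivalent of benzyl bromide with a weak base is expected to react at the free, more acidic 4'-OH.

**Step 9**
Reactants: 16 4'-(benzyloxy)-2'-hydroxy-6'-methoxyacetophenone
Product: 18 4'-(benzyloxy)-2',5'-dihydroxy-6'-methoxyacetophenone, via potassium aryl sulfate 17 (not isolated)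
Conditions: K2S2O8, aq. KOH/pyridine, 15–20 °C; HCl to pH 5, unreacted 16 extracted; then 2 M HCl, 80 °C, N2
Reagents that add atoms: potassium peroxodisulfate, [K+].[K+].[O-]S(=O)(=O)OOS(=O)(=O)[O-]
Why: Elbs persulfate oxidation: the phenolate of 16 attacks the peroxide oxygen of the peroxodisulfate through its para carbon C5', which is further activated by the two flanking alkoxy groups, and the sulfate monoester 17 is hydrolysed by dilute acid at the S–O bond faster than the aryl benzyl ether is cleaved.

**Step 10**
Reactants: 18 4'-(benzyloxy)-2',5'-dihydroxy-6'-methoxyacetophenone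
Product: 19 4'-(benzyloxy)-2'-hydroxy-5',6'-dimethoxyacetophenone
Conditions: MeI (1.05 equiv), K2CO3, acetone, reflux, N2
Reagents that add atoms: iodomethane, CI
Why: Selective Williamson methylation: of the two phenols only the new 5'-OH is free of chelation, so a slight excess of MeI with K2CO3 leaves the hydrogen-bonded 2'-OH that is needed for ring closure.

**Step 11**
Reactants: 14 4-(benzyloxy)-3-[(S)-4-(benzyloxy)-3-methylbutyl]benzaldehyde; 19 4'-(benzyloxy)-2'-hydroxy-5',6'-dimethoxyacetophenone
Product: 20 (E)-1-[4-(benzyloxy)-2-hydroxy-5,6-dimethoxyphenyl]-3-{4-(benzyloxy)-3-[(S)-4-(benzyloxy)-3-methylbutyl]phenyl}prop-2-en-1-one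
Conditions: KOH (50 % aq.), EtOH, rt; then 1 M HCl
Reagents that add atoms: none
Why: Claisen–Schmidt (crossed aldol) condensation: only ketone 19 can form an enolate, aldehyde 14 has no α-hydrogen, and E1cB loss of water gives the conjugated E enone, while the remote stereocentre has no acidic hydrogen.

**Step 12**
Reactants: 20 the 2'-hydroxychalcone
Product: 22 7-(benzyloxy)-2-{4-(benzyloxy)-3-[(S)-4-(benzyloxy)-3-methylbutyl]phenyl}-5,6-dimethoxy-4H-chromen-4-one, via flavanone 21 (not isolated)
Conditions: I2 (10 mol %), DMSO, 120 °C
Reagents that add atoms: none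
Why: Iodine/DMSO oxidative cyclisation: 6-endo oxa-Michael addition of the 2'-OH closes the O1–C2 bond to flavanone 21, iodination at C3 and loss of HI give the flavone, DMSO reoxidises HI to I2, and this two-stage entry to the flavonol avoids the aurone formation that alkaline H2O2 (Algar–Flynn–Oyamada) tends to cause with 6'-alkoxychalcones.

**Step 13**
Reactants: 22 the tri-O-benzyl flavone
Product: 24 7-(benzyloxy)-2-{4-(benzyloxy)-3-[(S)-4-(benzyloxy)-3-methylbutyl]phenyl}-3-hydroxy-5,6-dimethoxy-4H-chromen-4-one, via 2,3-epoxyflavanone 23 (not isolated)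
Conditions: DMDO (acetone solution, in portions), CH2Cl2, 0 °C; then p-TsOH·H2O (cat.), CH2Cl2, rt
Reagents that add atoms: dimethyldioxirane, CC1(C)OO1
Why: Dioxirane epoxidation of the enol-ether-like C2=C3 bond under neutral conditions gives the labile epoxide 23, whose acid-catalysed opening at C2 (cation stabilised by O1 and the aryl ring) and loss of H-3 deliver the 3-hydroxyflavone, and low temperature with portionwise dosing favours this reaction over the slower C–H oxidation of benzylic and tertiary positions.

**Step 14**
Reactants: 24 the tri-O-benzyl flavonol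
Product: 25 3,7-dihydroxy-2-{4-hydroxy-3-[(S)-4-hydroxy-3-methylbutyl]phenyl}-5,6-dimethoxy-4H-chromen-4-one (CNP0253239.1)
Conditions: H2 (1 atm), Pd(OH)2/C, THF/MeOH, rt, followed by LC and stopped at full debenzylation
Reagents that add atoms: none
Why: Catalytic hydrogenolysis cleaves the two aryl benzyl ethers and the primary alkyl benzyl ether at the benzylic C–O bonds, whereas the fully conjugated, hydrogen-bonded 3-hydroxychromone C2=C3 bond is reduced far more slowly, and the stereocentre has no bond to a reacting atom.

**Compound list**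
1 | 4-bromophenol | Oc1ccc(Br)cc1 | starting material
2 | allyl bromide | C=CCBr | starting material
3 | 1-(allyloxy)-4-bromobenzene | C=CCOc1ccc(Br)cc1 | intermediate
4 | 6-allyl-4-bromocyclohexa-2,4-dien-1-one (racemic, not isolated) | C=CCC1C=C(Br)C=CC1=O | intermediate
5 | 2-allyl-4-bromophenol | C=CCc1cc(Br)ccc1O | intermediate
6 | 2-allyl-1-(benzyloxy)-4-bromobenzene | C=CCc1cc(Br)ccc1OCc1ccccc1 | intermediate
7 | methacrolein | CC(=C)C=O | starting material
8 | (E)-4-[2-(benzyloxy)-5-bromophenyl]-2-methylbut-2-enal | O=C/C(C)=C/Cc1cc(Br)ccc1OCc1ccccc1 | intermediate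
9 | (S)-4-[2-(benzyloxy)-5-bromophenyl]-2-methylbutanal (not isolated) | Brc1ccc(OCc2ccccc2)c(CC[C@H](C)C=O)c1 | intermediate
10 | (S)-4-[2-(benzyloxy)-5-bromophenyl]-2-methylbutan-1-ol | Brc1ccc(OCc2ccccc2)c(CC[C@H](C)CO)c1 | intermediate
11 | 1-(benzyloxy)-2-[(S)-4-(benzyloxy)-3-methylbutyl]-4-bromobenzene | Brc1ccc(OCc2ccccc2)c(CC[C@H](C)COCc2ccccc2)c1 | intermediate
12 | {4-(benzyloxy)-3-[(S)-4-(benzyloxy)-3-methylbutyl]phenyl}lithium (not isolated) | [Li]c1ccc(OCc2ccccc2)c(CC[C@H](C)COCc2ccccc2)c1 | intermediate
13 | lithium alkoxide of the aryl(dimethylamino)methanol, the DMF adduct of 12 (not isolated) | [Li]OC(N(C)C)c1ccc(OCc2ccccc2)c(CC[C@H](C)COCc2ccccc2)c1 | intermediate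
14 | 4-(benzyloxy)-3-[(S)-4-(benzyloxy)-3-methylbutyl]benzaldehyde | O=Cc1ccc(OCc2ccccc2)c(CC[C@H](C)COCc2ccccc2)c1 | intermediate
15 | 2',4'-dihydroxy-6'-methoxyacetophenone | CC(=O)c1c(O)cc(O)cc1OC | starting material
16 | 4'-(benzyloxy)-2'-hydroxy-6'-methoxyacetophenone | CC(=O)c1c(O)cc(OCc2ccccc2)cc1OC | intermediate
17 | potassium 3-acetyl-6-(benzyloxy)-4-hydroxy-2-methoxyphenyl sulfate (not isolated) | CC(=O)c1c(O)cc(OCc2ccccc2)c(OS(=O)(=O)[O-])c1OC.[K+] | intermediate
18 | 4'-(benzyloxy)-2',5'-dihydroxy-6'-methoxyacetophenone | CC(=O)c1c(O)cc(OCc2ccccc2)c(O)c1OC | intermediate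
19 | 4'-(benzyloxy)-2'-hydroxy-5',6'-dimethoxyacetophenone | CC(=O)c1c(O)cc(OCc2ccccc2)c(OC)c1OC | intermediate
20 | (E)-2'-hydroxychalcone carrying the (S) side chain | COc1c(OCc2ccccc2)cc(O)c(C(=O)/C=C/c2ccc(OCc3ccccc3)c(CC[C@H](C)COCc3ccccc3)c2)c1OC | intermediate
21 | 7-(benzyloxy)-2-{4-(benzyloxy)-3-[(S)-4-(benzyloxy)-3-methylbutyl]phenyl}-5,6-dimethoxychroman-4-one (both C2 epimers, not isolated) | COc1c(OCc2ccccc2)cc2OC(c3ccc(OCc4ccccc4)c(CC[C@H](C)COCc4ccccc4)c3)CC(=O)c2c1OC | intermediate
22 | 7-(benzyloxy)-2-{4-(benzyloxy)-3-[(S)-4-(benzyloxy)-3-methylbutyl]phenyl}-5,6-dimethoxy-4H-chromen-4-one | COc1c(OCc2ccccc2)cc2oc(-c3ccc(OCc4ccccc4)c(CC[C@H](C)COCc4ccccc4)c3)cc(=O)c2c1OC | intermediate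
23 | 2,3-epoxide of 22 (both epoxide faces, not isolated) | COc1c(OCc2ccccc2)cc2OC3(c4ccc(OCc5ccccc5)c(CC[C@H](C)COCc5ccccc5)c4)OC3C(=O)c2c1OC | intermediate
24 | 7-(benzyloxy)-2-{4-(benzyloxy)-3-[(S)-4-(benzyloxy)-3-methylbutyl]phenyl}-3-hydroxy-5,6-dimethoxy-4H-chromen-4-one | COc1c(OCc2ccccc2)cc2oc(-c3ccc(OCc4ccccc4)c(CC[C@H](C)COCc4ccccc4)c3)c(O)c(=O)c2c1OC | intermediate
25 | 3,7-dihydroxy-2-{4-hydroxy-3-[(S)-4-hydroxy-3-methylbutyl]phenyl}-5,6-dimethoxy-4H-chromen-4-one (CNP0253239.1) | COc1c(O)cc2oc(-c3ccc(O)c(CC[C@H](C)CO)c3)c(O)c(=O)c2c1OC | target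

**Step count**
Total step count: 14.
Longest linear sequence: 11 (steps 1–7, then 11–14).

**Steps most likely to fail**

1. **Step 5.**
   - Risk: the bulky, very lipophilic enal may bind poorly or in a flipped orientation. That would mean slow turnover or poor facial selectivity at C2. The saturated aldehyde may also racemise by enolisation while it waits for the dehydrogenase.
   - Fallback: it sets out from 8 and replaces biocatalysis by transition-metal asymmetric hydrogenation. Luche reduction (NaBH4, CeCl3·7H2O, MeOH, 0 °C) should give (E)-4-[2-(benzyloxy)-5-bromophenyl]-2-methylbut-2-en-1-ol F1. The trisubstituted allylic alcohol is then hydrogenated with a homogeneous chiral catalyst, either an Ir phosphinooxazoline BArF complex (H2 50 bar, CH2Cl2) or Ru(OAc)2(BINAP) (MeOH, H2). The ligand antipode is chosen in a test run so that the (S) alcohol forms. ArBr and the benzyl ether tolerate these catalysts, and the route is rejoined at 10.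

2. **Step 13.**
   - Risk: epoxidation of the carbonyl-conjugated C2=C3 bond may be slow. The excess dioxirane could then start to oxidise benzylic ether C–H bonds or insert into the tertiary C–H bond of the side chain.
   - Fallback: it sets out from 22 and reverses the polarity at C3. LDA (THF, −78 °C) should give the 3-lithioflavone F2. Trimethyl borate traps it as the dimethyl flavon-3-ylboronate F3. Oxidation with H2O2/AcOH (0 °C → rt) converts the C–B bond into C–OH, and the route is rejoined at 24.

3. **Step 9.**
   - Risk: low conversion, over-oxidation of the electron-rich hydroquinone to coloured polymeric material, and partial loss of the benzyl group during the acid hydrolysis.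
   - Fallback: it sets out from 16 and passes through the quinone oxidation level. Teuber oxidation with Fremy's salt (potassium nitrosodisulfonate, KH2PO4 buffer, acetone/H2O, rt) should give 2-acetyl-5-(benzyloxy)-3-methoxy-1,4-benzoquinone F4. Aqueous Na2S2O4 (Et2O/H2O, rt) reduces it to the hydroquinone, and the route is rejoined at 18.

**Further compounds**
F1 | step 5 | (E)-4-[2-(benzyloxy)-5-bromophenyl]-2-methylbut-2-en-1-ol | OC/C(C)=C/Cc1cc(Br)ccc1OCc1ccccc1
F2 | step 13 | 3-lithio derivative of flavone 22 | COc1c(OCc2ccccc2)cc2oc(-c3ccc(OCc4ccccc4)c(CC[C@H](C)COCc4ccccc4)c3)c([Li])c(=O)c2c1OC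
F3 | step 13 | dimethyl boronate at C3 of flavone 22 | COc1c(OCc2ccccc2)cc2oc(-c3ccc(OCc4ccccc4)c(CC[C@H](C)COCc4ccccc4)c3)c(B(OC)OC)c(=O)c2c1OC
F4 | step 9 | 2-acetyl-5-(benzyloxy)-3-methoxy-1,4-benzoquinone | CC(=O)C1=C(OC)C(=O)C(OCc2ccccc2)=CC1=O
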